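**Plan**

- Numbering is that of the eremophilane skeleton (ring A: C1–C5, C10; ring B: C5–C10; C14 on C5, C15 on C4, C11–C13 on C7); β is the face of C14, α the opposite face.
- Retrosynthesis: cut the ester at O3 (acyl chain from (R)-propylene oxide, acetylide, angelic acid and CO2), then ring B at C6–C7 and C9–C10, then ring A at C3–C4 and C5–C10 (Diels–Alder).
- Forward: ring A from a diacetoxybutadiene and tiglic aldehyde; ring B by a one-pot condensation/allylic alkylation with a 4-oxygenated acetoacetate; then C7 ester → isopropenyl, C8 ketone → alcohol, acylation at O3, alkyne semihydrogenation, deprotection.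
- Enabling feature: in ring B the C8 carbonyl lies between C7 and C9, so one keto ester supplies both nucleophilic carbons, while the quaternary C5 of ring A carries both electrophilic carbons, the C6 aldehyde and the allylic C10 acetate.
- Stereochemistry: one catalytic endo Diels–Alder sets C3, C4, C5 and the C10 acetate; C10 follows by net retention in the palladium step; C9 and C7 settle equatorial under equilibrating conditions; C8 comes from a bulky hydride; the chain carbinol comes from (R)-propylene oxide and the Z-enoate from syn semihydrogenation.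

Key step: step 2

Assumption: the (R)-prolinol-derived oxazaborolidinium catalyst is taken to give the enantiomer of the Diels–Alder adduct that is drawn; if the facial sense is the opposite, its enantiomer is used.

**Route**

Step 1
Reactants: 1 (1E,3E)-buta-1,3-diene-1,4-diyl diacetate; 2 (E)-2-methylbut-2-enal (tiglic aldehyde)
Product: 3 (1R,4S,5R,6R)-5-formyl-5,6-dimethylcyclohex-2-ene-1,4-diyl diacetate (ring A: formyl C6 on C5, acetoxy groups on C3 and C10, all three α; C14 and C15 β; alkene C1=C2)
Conditions: B-(o-tolyl)oxazaborolidine from (R)-diphenylprolinol (20 mol %), Tf2NH (20 mol %), CH2Cl2, −78 → −20 °C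
Reagents that add atoms: none
Why: Endo-selective catalytic asymmetric Diels–Alder reaction in which the symmetric diene removes any regiochemical issue, the E geometry of the enal becomes the cis C4/C5 methyl pair, the endo transition state places the formyl group cis to both acetoxy groups (C3 and C10), and the chiral oxazaborolidinium Lewis acid selects the face of the enal.

Step 2
Reactants: 3 (1R,4S,5R,6R)-5-formyl-5,6-dimethylcyclohex-2-ene-1,4-diyl diacetate; 4 ethyl 4-(benzyloxy)-3-oxobutanoate
Product: 6 ethyl 3α-acetoxy-9β-benzyloxy-4β,5β-dimethyl-8-oxo-10βH-decal-1,6-diene-7-carboxylate, via alkylidene keto ester 5 (not isolated)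
Conditions: piperidine/AcOH (5 mol % each), 4 Å MS, toluene, 45 °C; then Pd(PPh3)4 (5 mol %), DBU (1.2 equiv), THF, rt
Reagents that add atoms: none
Why: Knoevenagel condensation of the hindered C6 aldehyde with the active methylene C7 of 4 gives the alkylidene keto ester 5 (C6=C7), whose E and Z isomers interconvert by reversible amine addition; zerovalent palladium then ionizes the C10 acetate with inversion to a π-allyl complex (C10–C1–C2), and the DBU-generated cross-conjugated dienolate attacks through C9 on the face opposite to palladium, forming C9–C10. The closest known reaction types are the Knoevenagel condensation and the intramolecular Tsuji–Trost alkylation of cyclohexenyl acetates by stabilized enolates. Ring B closes in a 6-exo mode with respect to the allyl unit (the attacked terminus C10 lies in the new ring, C1=C2 stays outside it). C10 is set by double inversion, that is net retention relative to the C10 acetate that step 1 placed cis to the formyl group, so the new bond is cis to C6 and the ring fusion is cis (10β-H); C9 stays epimerizable next to the C8 ketone and should settle with the benzyloxy group equatorial (β). The step needs C- rather than O-allylation and attack at C10 rather than C2; the short tether from C5 lets only C10 be reached through a six-membered transition state, O-allylation is reversible under palladium, and ionization of the remote C3 acetate has no reachable nucleophile and should revert.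

Step 3
Reactants: 6 ethyl 3α-acetoxy-9β-benzyloxy-4β,5β-dimethyl-8-oxo-10βH-decal-1,6-diene-7-carboxylate
Product: 7 ethyl 3α-acetoxy-9β-benzyloxy-4β,5β-dimethyl-8-oxo-10βH-decalin-7β-carboxylate (keto form drawn)
Conditions: H2 (1 atm), [Ir(cod)(PCy3)(py)]PF6 (5 mol %), CH2Cl2, rt
Reagents that add atoms: none
Why: Homogeneous hydrogenation with the cationic iridium catalyst should saturate the ring A alkene and the electron-poor C6=C7 bond without hydrogenolysis of the allylic acetate or the benzyl ether, and C7 is not fixed here because it equilibrates through the enol to the equatorial (β) ester.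

Step 4
Reactants: 7 ethyl 3α-acetoxy-9β-benzyloxy-4β,5β-dimethyl-8-oxo-10βH-decalin-7β-carboxylate
Product: 8 ethyl 3α-acetoxy-9β-benzyloxy-8β-hydroxy-4β,5β-dimethyl-10βH-decalin-7β-carboxylate
Conditions: LiBH(s-Bu)3, THF, −78 °C; aq. NH4Cl
Reagents that add atoms: none
Why: Substrate-controlled ketone reduction in which the bulky trialkylborohydride should attack C8 from the equatorial direction, because the carbonyl is flanked by the equatorial C7 ester and C9 benzyloxy groups, giving the axial 8β-alcohol cis to both neighbours.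

Step 5
Reactants: 8 ethyl 3α-acetoxy-9β-benzyloxy-8β-hydroxy-4β,5β-dimethyl-10βH-decalin-7β-carboxylate
Product: 9 ethyl 3α-acetoxy-8β,9β-dihydroxy-4β,5β-dimethyl-10βH-decalin-7β-carboxylate
Conditions: H2 (1 atm), Pd(OH)2/C, EtOAc/EtOH, rt
Reagents that add atoms: none
Why: Hydrogenolysis of the benzyl ether, run only now that no alkene or allylic C–O bond is left, touches no stereocentre.

Step 6
Reactants: 9 ethyl 3α-acetoxy-8β,9β-dihydroxy-4β,5β-dimethyl-10βH-decalin-7β-carboxylate
Product: 10 ethyl 3α-acetoxy-8β,9β-(isopropylidenedioxy)-4β,5β-dimethyl-10βH-decalin-7β-carboxylate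
Conditions: Me2C(OMe)2, PPTS (cat.), CH2Cl2, rt
Reagents that add atoms: 2,2-dimethoxypropane, COC(C)(C)OC
Why: Acid-catalysed transacetalization closes the dioxolane on the cis (axial/equatorial) 8,9-diol and leaves the ethyl ester and the C3 acetate untouched.

Step 7
Reactants: 10 ethyl 3α-acetoxy-8β,9β-(isopropylidenedioxy)-4β,5β-dimethyl-10βH-decalin-7β-carboxylate
Product: 12 7β-acetyl-8β,9β-(isopropylidenedioxy)-4β,5β-dimethyl-10βH-decalin-3α-ol, via N-methoxy-N-methylamide 11 (not isolated)
Conditions: MeNH(OMe)·HCl, i-PrMgCl, THF, −20 → 0 °C; then MeMgBr, 0 °C → rt; aq. NH4Cl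
Reagents that add atoms: methylmagnesium bromide, C[Mg]Br; N,O-dimethylhydroxylamine hydrochloride, CNOC.Cl (its atoms stay only in 11)
Why: One-pot Weinreb ketone synthesis in which the chloromagnesium amide turns the ethyl ester into the N-methoxy-N-methylamide and cleaves the C3 acetate, and the chelated adduct with MeMgBr releases the methyl ketone only on quench, so that C7 next to the new ketone is not exposed to base.

Step 8
Reactants: 12 7β-acetyl-8β,9β-(isopropylidenedioxy)-4β,5β-dimethyl-10βH-decalin-3α-ol
Product: 13 8β,9β-(isopropylidenedioxy)-10βH-eremophil-11-en-3α-ol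
Conditions: Zn, CH2Br2, TiCl4, THF/CH2Cl2, 0 °C → rt
Reagents that add atoms: dibromomethane, BrCBr
Why: Takai–Lombardo methylenation with the non-basic reagent from Zn, CH2Br2 and TiCl4 should convert the enolizable β-alkoxy methyl ketone into the isopropenyl group without epimerizing C7 or eliminating the C8 oxygen.

Step 9
Reactants: 14 (R)-2-methyloxirane
Product: 15 (R)-pent-4-yn-2-ol
Conditions: LiC≡CH·H2NCH2CH2NH2, DMSO, 0 °C → rt; aq. NH4Cl
Reagents that add atoms: lithium acetylide–ethylenediamine complex, [Li]C#C.NCCN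
Why: SN2 ring opening of the epoxide by the acetylide at the unsubstituted carbon leaves the stereocentre of the (R)-epoxide untouched.

Step 10
Reactants: 15 (R)-pent-4-yn-2-ol; 16 (Z)-2-methylbut-2-enoic acid (angelic acid)
Product: 18 (R)-pent-4-yn-2-yl (Z)-2-methylbut-2-enoate, via mixed anhydride 17 (not isolated)
Conditions: 2,4,6-Cl3C6H2COCl, Et3N, toluene, rt; then 15, 80 °C
Reagents that add atoms: 2,4,6-trichlorobenzoyl chloride, O=C(Cl)c1c(Cl)cc(Cl)cc1Cl (its atoms stay only in 17)
Why: Yamaguchi-type esterification through the mixed anhydride without a nucleophilic catalyst should keep the Z (angelate) geometry, and the carbinol centre is retained because only its O–H bond is broken.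

Step 11
Reactants: 18 (R)-pent-4-yn-2-yl (Z)-2-methylbut-2-enoate
Product: 19 (R)-5-{[(Z)-2-methylbut-2-enoyl]oxy}hex-2-ynoic acid
Conditions: AgI (2 mol %), Cs2CO3, CO2 (1 atm), DMF, 50 °C; then aq. HCl
Reagents that add atoms: carbon dioxide, O=C=O
Why: Silver-catalysed C–H carboxylation of the terminal alkyne with CO2 tolerates the ester and creates no stereocentre.

Step 12
Reactants: 13 8β,9β-(isopropylidenedioxy)-10βH-eremophil-11-en-3α-ol; 19 (R)-5-{[(Z)-2-methylbut-2-enoyl]oxy}hex-2-ynoic acid
Product: 20 8β,9β-(isopropylidenedioxy)-10βH-eremophil-11-en-3α-yl (R)-5-{[(Z)-2-methylbut-2-enoyl]oxy}hex-2-ynoate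
Conditions: DCC, DMAP (cat.), CH2Cl2, 0 °C → rt
Reagents that add atoms: none
Why: Steglich esterification of the only free hydroxyl group (equatorial O3) with the alkynoic acid proceeds with retention at C3 because the C3–O bond is not broken.

Step 13
Reactants: 20 8β,9β-(isopropylidenedioxy)-10βH-eremophil-11-en-3α-yl (R)-5-{[(Z)-2-methylbut-2-enoyl]oxy}hex-2-ynoate
Product: 21 8β,9β-(isopropylidenedioxy)-10βH-eremophil-11-en-3α-yl (2Z,5R)-5-{[(Z)-2-methylbut-2-enoyl]oxy}hex-2-enoate
Conditions: H2 (1 atm), Pd/CaCO3 poisoned with Pb(OAc)2, quinoline, EtOAc, rt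
Reagents that add atoms: none
Why: Semihydrogenation of the ynoate over the lead-poisoned palladium catalyst adds hydrogen syn to give the Z-enoate and should leave the isopropenyl and angelate alkenes alone.

Step 14
Reactants: 21 8β,9β-(isopropylidenedioxy)-10βH-eremophil-11-en-3α-yl (2Z,5R)-5-{[(Z)-2-methylbut-2-enoyl]oxy}hex-2-enoate
Product: 22 8β,9β-dihydroxy-10βH-eremophil-11-en-3α-yl (2Z,5R)-5-{[(Z)-2-methylbut-2-enoyl]oxy}hex-2-enoate (CNP0395983.1)
Conditions: AcOH/H2O (4:1), 40 °C
Reagents that add atoms: none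
Why: Mild acid hydrolysis of the isopropylidene acetal frees the 8,9-diol without touching the esters or the alkenes.

**Compound list**

1 | (1E,3E)-buta-1,3-diene-1,4-diyl diacetate | CC(=O)O/C=C/C=C/OC(C)=O | starting material
2 | (E)-2-methylbut-2-enal (tiglic aldehyde) | C/C=C(\C)C=O | starting material
3 | (1R,4S,5R,6R)-5-formyl-5,6-dimethylcyclohex-2-ene-1,4-diyl diacetate | O=C[C@@]1(C)[C@H](C=C[C@@H](OC(C)=O)[C@@H]1C)OC(C)=O | intermediate
4 | ethyl 4-(benzyloxy)-3-oxobutanoate | CCOC(=O)CC(=O)COCc1ccccc1 | starting material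
5 | alkylidene keto ester, C6=C7 (E/Z mixture; the isomer with the C8 ketone cis to C5 is drawn) | CCOC(=O)/C(=C/[C@@]1(C)[C@H](C=C[C@@H](OC(C)=O)[C@@H]1C)OC(C)=O)C(=O)COCc1ccccc1 | intermediate
6 | ethyl 3α-acetoxy-9β-benzyloxy-4β,5β-dimethyl-8-oxo-10βH-decal-1,6-diene-7-carboxylate | CCOC(=O)C1=C[C@@]2(C)[C@H](C=C[C@@H](OC(C)=O)[C@@H]2C)[C@@H](OCc3ccccc3)C1=O | intermediate
7 | ethyl 3α-acetoxy-9β-benzyloxy-4β,5β-dimethyl-8-oxo-10βH-decalin-7β-carboxylate | CCOC(=O)[C@H]1C[C@@]2(C)[C@H](CC[C@@H](OC(C)=O)[C@@H]2C)[C@@H](OCc3ccccc3)C1=O | intermediate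
8 | ethyl 3α-acetoxy-9β-benzyloxy-8β-hydroxy-4β,5β-dimethyl-10βH-decalin-7β-carboxylate | CCOC(=O)[C@H]1C[C@@]2(C)[C@H](CC[C@@H](OC(C)=O)[C@@H]2C)[C@@H](OCc3ccccc3)[C@H]1O | intermediate
9 | ethyl 3α-acetoxy-8β,9β-dihydroxy-4β,5β-dimethyl-10βH-decalin-7β-carboxylate | CCOC(=O)[C@H]1C[C@@]2(C)[C@H](CC[C@@H](OC(C)=O)[C@@H]2C)[C@@H](O)[C@H]1O | intermediate
10 | ethyl 3α-acetoxy-8β,9β-(isopropylidenedioxy)-4β,5β-dimethyl-10βH-decalin-7β-carboxylate | CCOC(=O)[C@H]1C[C@@]2(C)[C@H](CC[C@@H](OC(C)=O)[C@@H]2C)[C@H]3OC(C)(C)O[C@@H]13 | intermediate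
11 | 3α-hydroxy-8β,9β-(isopropylidenedioxy)-N-methoxy-N,4β,5β-trimethyl-10βH-decalin-7β-carboxamide | CON(C)C(=O)[C@H]1C[C@@]2(C)[C@H](CC[C@@H](O)[C@@H]2C)[C@H]3OC(C)(C)O[C@@H]13 | intermediate
12 | 7β-acetyl-8β,9β-(isopropylidenedioxy)-4β,5β-dimethyl-10βH-decalin-3α-ol | CC(=O)[C@H]1C[C@@]2(C)[C@H](CC[C@@H](O)[C@@H]2C)[C@H]3OC(C)(C)O[C@@H]13 | intermediate
13 | 8β,9β-(isopropylidenedioxy)-10βH-eremophil-11-en-3α-ol | C=C(C)[C@H]1C[C@@]2(C)[C@H](CC[C@@H](O)[C@@H]2C)[C@H]3OC(C)(C)O[C@@H]13 | intermediate
14 | (R)-2-methyloxirane | C[C@@H]1CO1 | starting material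
15 | (R)-pent-4-yn-2-ol | C[C@@H](O)CC#C | intermediate
16 | (Z)-2-methylbut-2-enoic acid (angelic acid) | C/C=C(/C)C(=O)O | starting material
17 | (Z)-2-methylbut-2-enoic 2,4,6-trichlorobenzoic anhydride | C/C=C(/C)C(=O)OC(=O)c1c(Cl)cc(Cl)cc1Cl | intermediate
18 | (R)-pent-4-yn-2-yl (Z)-2-methylbut-2-enoate | C#CC[C@@H](C)OC(=O)/C(C)=C\C | intermediate
19 | (R)-5-{[(Z)-2-methylbut-2-enoyl]oxy}hex-2-ynoic acid | OC(=O)C#CC[C@@H](C)OC(=O)/C(C)=C\C | intermediate
20 | 8β,9β-(isopropylidenedioxy)-10βH-eremophil-11-en-3α-yl (R)-5-{[(Z)-2-methylbut-2-enoyl]oxy}hex-2-ynoate | C=C(C)[C@H]1C[C@@]2(C)[C@H](CC[C@@H](OC(=O)C#CC[C@@H](C)OC(=O)/C(C)=C\C)[C@@H]2C)[C@H]3OC(C)(C)O[C@@H]13 | intermediate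
21 | 8β,9β-(isopropylidenedioxy)-10βH-eremophil-11-en-3α-yl (2Z,5R)-5-{[(Z)-2-methylbut-2-enoyl]oxy}hex-2-enoate | C=C(C)[C@H]1C[C@@]2(C)[C@H](CC[C@@H](OC(=O)/C=C\C[C@@H](C)OC(=O)/C(C)=C\C)[C@@H]2C)[C@H]3OC(C)(C)O[C@@H]13 | intermediate
22 | 8β,9β-dihydroxy-10βH-eremophil-11-en-3α-yl (2Z,5R)-5-{[(Z)-2-methylbut-2-enoyl]oxy}hex-2-enoate (CNP0395983.1) | C=C(C)[C@H]1C[C@@]2(C)[C@H](CC[C@@H](OC(=O)/C=C\C[C@@H](C)OC(=O)/C(C)=C\C)[C@@H]2C)[C@@H](O)[C@H]1O | target

**Step count and risks**

Total step count: 14. Longest linear sequence: 11 steps (steps 1–8, then 12–14); steps 9–11 make the acyl chain.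

Steps most likely to fail:

1. Step 2. The ring closure may go astray by O-allylation of the dienolate, by unproductive ionization and diene-forming elimination at the remaining C3 allylic acetate, or by sluggish condensation of the hindered aldehyde. Fallback: starting from 3 and 4, the Knoevenagel condensation is run alone and 5 is isolated. The ketone of 5 is converted with TBSOTf/Et3N (CH2Cl2, −78 °C) into the tert-butyldimethylsilyl dienol ether F1. Ring B is then closed without palladium by Lewis-acid ionization of the C10 acetate (TMSOTf or ZnCl2, CH2Cl2, −78 → −20 °C) and capture of the allyl cation by the tethered enol silane, a Mukaiyama-type allylic alkylation. The tether again permits only cis delivery to C10, and aqueous work-up returns the route at 6.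

2. Step 1. The trisubstituted enal may react too slowly with the acetoxy diene, and endo or facial selectivity may erode at the temperature then needed. Fallback: starting from 1 and 2, the cycloaddition is run with an achiral Lewis acid (Me2AlCl, CH2Cl2, −40 °C) to give the racemic adduct F2. Condensation with (1R,2R)-N,N'-dimethyl-1,2-diphenylethane-1,2-diamine (4 Å MS, Et2O, rt) gives two diastereomeric aminals, the aminal of the desired enantiomer F3 and the aminal of its mirror-image aldehyde F4. These are separated by chromatography, and hydrolysis of F3 (aq. AcOH, THF, rt) returns the route at 3 and recovers the diamine.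

3. Step 4. The basic hydride may convert the enol-rich β-keto ester into its unreactive enolate so that reduction stalls, or facial selectivity at C8 may be poor. Fallback: starting from 7, the hydride reagent is replaced by an enzyme-controlled reduction with a screened ketoreductase (NADPH, glucose/glucose dehydrogenase recycling, phosphate buffer pH 7 with DMSO cosolvent, 30 °C). This works on the keto tautomer under neutral conditions while C7 equilibrates, the known behaviour of 2-oxocycloalkanecarboxylates, which give cis hydroxy esters. It makes no new compound (F0) and returns the route at 8.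

Further compounds
F1 | step 2 | tert-butyldimethylsilyl dienol ether of 5 (C8 silyloxy, C8=C9; enol ether geometry not defined) | CCOC(=O)/C(=C/[C@@]1(C)[C@H](C=C[C@@H](OC(C)=O)[C@@H]1C)OC(C)=O)C(O[Si](C)(C)C(C)(C)C)=COCc1ccccc1
F2 | step 1 | racemic 5-formyl-5,6-dimethylcyclohex-2-ene-1,4-diyl diacetate (both enantiomers) | O=C[C@@]1(C)[C@H](C=C[C@@H](OC(C)=O)[C@@H]1C)OC(C)=O.O=C[C@]1(C)[C@@H](C=C[C@H](OC(C)=O)[C@H]1C)OC(C)=O
F3 | step 1 | aminal of 3 with (1R,2R)-N,N'-dimethyl-1,2-diphenylethane-1,2-diamine (2-substituted (4R,5R)-1,3-dimethyl-4,5-diphenylimidazolidine) | CN1[C@H](c2ccccc2)[C@@H](c2ccccc2)N(C)C1[C@@]1(C)[C@H](C=C[C@@H](OC(C)=O)[C@@H]1C)OC(C)=O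
F4 | step 1 | diastereomeric aminal from the enantiomer of 3 | CN1[C@H](c2ccccc2)[C@@H](c2ccccc2)N(C)C1[C@]1(C)[C@@H](C=C[C@H](OC(C)=O)[C@H]1C)OC(C)=O
F0 | step 4 | none | none
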